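**Retrosynthetic overview**

Numbering follows cyclodeca[b]furan: O1, C2(=O), C3(=CH2), C3a, C4 (O-glycolate), C6 (CH2OAc)=C7, C10 (CH3), C11a (O1–CH).
Enabling feature: the five atoms of the α-methylene-γ-butyrolactone are an aldehyde C=O (C11a, O1), one CO (C2) and the inner π-bond of a terminal allene (C3a=C3, with =CH2 as the outer carbon); the ring-fusion bond C3a–C11a is also a bond of the ten-membered ring.
Key disconnection: C2–C3 and C3a–C11a (with O1–C2) by a carbonylative [2+2+1] of the acyclic allenyl aldehyde 15; the cyclodecene and the lactone form together in this step, and the two esters are set afterwards.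
15 comes from the C6=C7 olefination of phosphono lactone 7 (from glycidyl ether 5 and phosphonoacetate 6; carries C4) with aldehyde 4 (from (S)-citronellal 1; carries C10); this temporary butyrolactone is reduced open to the C4–OH/C6–CH2OH pair, and the allene is then built from the C3a aldehyde.

Key step: step 12

Remark: 5 is taken as a purchasable building block; it is otherwise one step from (R)-glycidol (NaH, 4-methoxybenzyl chloride).

**Step 1**
Reactants: 1 (S)-citronellal
Product: 2 (3S)-1,1-dimethoxy-3,7-dimethyloct-6-ene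
Conditions: HC(OMe)3, MeOH, PPTS (cat.), rt
Reagents that add atoms: trimethyl orthoformate, COC(OC)OC
Why: Acid-catalysed acetalisation with the orthoformate as water scavenger masks the aldehyde that becomes C11a, the mild acid avoiding the carbonyl-ene cyclisation of citronellal and leaving the methyl-bearing centre untouched.

**Step 2**
Reactants: 2 (3S)-1,1-dimethoxy-3,7-dimethyloct-6-ene
Product: 4 (4S)-6,6-dimethoxy-4-methylhexanal, via secondary ozonide 3 (not isolated)
Conditions: O3, CH2Cl2, −78 °C; then PPh3, −78 °C → rt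
Reagents that add atoms: ozone, [O-][O+]=O
Why: Ozonolysis with reductive work-up cleaves the only alkene to the aldehyde (future C7) and acetone, the stereocentre being remote from the reacting site.

**Step 3**
Reactants: 5 (S)-4-methoxybenzyl glycidyl ether; 6 triethyl phosphonoacetate
Product: 7 diethyl [(5S)-5-{[(4-methoxybenzyl)oxy]methyl}-2-oxooxolan-3-yl]phosphonate (both C3 epimers)
Conditions: NaOEt, EtOH, 70 °C; then AcOH
Reagents that add atoms: none
Why: Epoxide ring-opening/lactonisation: the phosphonoacetate anion attacks the epoxide CH2 terminus (SN2) and the resulting alkoxide closes onto the ester, so the epoxide stereocentre becomes C4 of the target with its C–O bond untouched.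

**Step 4**
Reactants: 7 diethyl [(5S)-5-{[(4-methoxybenzyl)oxy]methyl}-2-oxooxolan-3-yl]phosphonate; 4 (4S)-6,6-dimethoxy-4-methylhexanal
Product: 8 (3E,5S)-3-[(4S)-6,6-dimethoxy-4-methylhexylidene]-5-{[(4-methoxybenzyl)oxy]methyl}oxolan-2-one
Conditions: KOtBu, THF, −78 → 0 °C
Reagents that add atoms: none
Why: Horner–Wadsworth–Emmons olefination of the stabilised lactone phosphonate should favour the E-alkylidene lactone (alkyl chain anti to the carbonyl), which is the geometry in which the future ring carbons C5 and C8 are cis across C6=C7.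

**Step 5**
Reactants: 8 (3E,5S)-3-[(4S)-6,6-dimethoxy-4-methylhexylidene]-5-{[(4-methoxybenzyl)oxy]methyl}oxolan-2-one
Product: 9 (2S,4E,8S)-4-(hydroxymethyl)-10,10-dimethoxy-1-[(4-methoxybenzyl)oxy]-8-methyldec-4-en-2-ol
Conditions: DIBAL-H (4 equiv), CH2Cl2, −78 → 0 °C; Rochelle salt
Reagents that add atoms: none
Why: DIBAL-H 1,2-reduction of the unsaturated lactone (through the lactol) opens the temporary ring to the primary allylic and the secondary alcohol without touching the alkene geometry, the acetal or the PMB ether.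

**Step 6**
Reactants: 9 (2S,4E,8S)-4-(hydroxymethyl)-10,10-dimethoxy-1-[(4-methoxybenzyl)oxy]-8-methyldec-4-en-2-ol
Product: 10 (2S,4E,8S)-2-[(tert-butyldimethylsilyl)oxy]-4-{[(tert-butyldimethylsilyl)oxy]methyl}-10,10-dimethoxy-1-[(4-methoxybenzyl)oxy]-8-methyldec-4-ene
Conditions: TBSCl, imidazole, DMAP (cat.), DMF, 40 °C
Reagents that add atoms: tert-butyldimethylsilyl chloride, CC(C)(C)[Si](C)(C)Cl
Why: Silyl ether formation at both hydroxyls under basic conditions that leave the dimethyl acetal intact.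

**Step 7**
Reactants: 10 (2S,4E,8S)-2-[(tert-butyldimethylsilyl)oxy]-4-{[(tert-butyldimethylsilyl)oxy]methyl}-10,10-dimethoxy-1-[(4-methoxybenzyl)oxy]-8-methyldec-4-ene
Product: 11 (2S,4E,8S)-2-[(tert-butyldimethylsilyl)oxy]-4-{[(tert-butyldimethylsilyl)oxy]methyl}-10,10-dimethoxy-8-methyldec-4-en-1-ol
Conditions: DDQ, CH2Cl2/pH 7 buffer, 0 °C
Reagents that add atoms: none
Why: Oxidative PMB ether cleavage with DDQ frees only the primary alcohol, the silyl ethers, the buffered acetal and the trisubstituted alkene being inert.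

**Step 8**
Reactants: 11 (2S,4E,8S)-2-[(tert-butyldimethylsilyl)oxy]-4-{[(tert-butyldimethylsilyl)oxy]methyl}-10,10-dimethoxy-8-methyldec-4-en-1-ol
Product: 12 (2S,4E,8S)-2-[(tert-butyldimethylsilyl)oxy]-4-{[(tert-butyldimethylsilyl)oxy]methyl}-10,10-dimethoxy-8-methyldec-4-enal
Conditions: Dess–Martin periodinane, pyridine, CH2Cl2, 0 °C
Reagents that add atoms: none
Why: Dess–Martin oxidation gives the α-silyloxy aldehyde under buffered conditions that should not epimerise the adjacent centre.

**Step 9**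
Reactants: 12 (2S,4E,8S)-2-[(tert-butyldimethylsilyl)oxy]-4-{[(tert-butyldimethylsilyl)oxy]methyl}-10,10-dimethoxy-8-methyldec-4-enal
Product: 13 (3S,6E,9S)-9-[(tert-butyldimethylsilyl)oxy]-7-{[(tert-butyldimethylsilyl)oxy]methyl}-1,1-dimethoxy-3-methylundec-6-en-10-yne
Conditions: dimethyl (1-diazo-2-oxopropyl)phosphonate, K2CO3, MeOH, 0 °C → rt
Reagents that add atoms: Ohira–Bestmann reagent, COP(=O)(OC)C(=[N+]=[N-])C(C)=O
Why: Seyferth–Gilbert homologation in its Ohira–Bestmann form converts the aldehyde into the terminal alkyne with mild base at low temperature, conditions under which α-silyloxy aldehydes normally keep their configuration.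

**Step 10**
Reactants: 13 (3S,6E,9S)-9-[(tert-butyldimethylsilyl)oxy]-7-{[(tert-butyldimethylsilyl)oxy]methyl}-1,1-dimethoxy-3-methylundec-6-en-10-yne
Product: 14 (3S,6E,9S)-9-[(tert-butyldimethylsilyl)oxy]-7-{[(tert-butyldimethylsilyl)oxy]methyl}-1,1-dimethoxy-3-methyldodeca-6,10,11-triene
Conditions: (CH2O)n, CuBr, iPr2NH, 1,4-dioxane, reflux
Reagents that add atoms: formaldehyde (as paraformaldehyde), C=O
Why: Crabbé homologation (Mannich reaction of the copper acetylide, then hydride transfer and loss of the imine) turns the terminal alkyne into the terminal allene without touching the propargylic C–O centre.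

**Step 11**
Reactants: 14 (3S,6E,9S)-9-[(tert-butyldimethylsilyl)oxy]-7-{[(tert-butyldimethylsilyl)oxy]methyl}-1,1-dimethoxy-3-methyldodeca-6,10,11-triene
Product: 15 (3S,6E,9S)-9-[(tert-butyldimethylsilyl)oxy]-7-{[(tert-butyldimethylsilyl)oxy]methyl}-3-methyldodeca-6,10,11-trienal
Conditions: LiBF4, MeCN/H2O (98:2), rt
Reagents that add atoms: water, O
Why: Mild Lewis-acid acetal hydrolysis frees the aldehyde while the TBS ethers and the allene should survive.

**Step 12**
Reactants: 15 (3S,6E,9S)-9-[(tert-butyldimethylsilyl)oxy]-7-{[(tert-butyldimethylsilyl)oxy]methyl}-3-methyldodeca-6,10,11-trienal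
Product: 16 (3aS,4S,6E,10S,11aS)-4-[(tert-butyldimethylsilyl)oxy]-6-{[(tert-butyldimethylsilyl)oxy]methyl}-10-methyl-3-methylidene-3a,4,5,8,9,10,11,11a-octahydrocyclodeca[b]furan-2(3H)-one
Conditions: Ru3(CO)12 (5 mol%), CO (20 atm), 1,4-dioxane (2 mM), 120 °C
Reagents that add atoms: carbon monoxide, [C-]#[O+]
Why: Proposed new method: Ru(0) should couple the inner allene π-bond and the aldehyde C=O oxidatively to an oxaruthenacyclopentane (C3a–C11a bond, Ru on the central allene carbon C3), CO then inserts into the Ru–C3 bond (C2–C3 bond) and C–O reductive elimination closes the lactone and releases Ru(0), the whole being a hetero-Pauson–Khand reaction. The closest known reaction type is the Ru3(CO)12- or Mo(CO)6-mediated cyclocarbonylation of allenyl aldehydes to bicyclic α-methylene-γ-butyrolactones, shown so far only with five- to seven-membered carbocycles; the ten-membered closure is the untested part, and intermolecular Ru-catalysed couplings of C=O, C=C and CO indicate that a short tether is not a mechanistic requirement. Ring closures: the cyclodecene by metal-templated 10-exo C–C bond formation at the substituted allene terminus under high dilution, the γ-lactone by reductive elimination from the acyl(alkoxy)ruthenium species. C3a: the tether can deliver the aldehyde only to the allene face on which C5 lies, which with H-4 eclipsing the allene (allylic strain) is the face anti to the C4 silyloxy group and gives (3aS). C11a: both tether ends should sit on one face of the five-membered metallacycle, so H-3a and H-11a should end up cis as in the known bicyclic cases. The step needs the proximal rather than the distal allene π-bond (the course of the known Ru and Mo examples), the aldehyde rather than the trisubstituted C6=C7 alkene as partner (such alkenes do not enter these metallacycles) and cyclisation rather than oligomerisation (2 mM); silyl ethers instead of esters at the C4 oxygen and at the C6 CH2O group remove any π-allyl pathway.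

**Step 13**
Reactants: 16 (3aS,4S,6E,10S,11aS)-4-[(tert-butyldimethylsilyl)oxy]-6-{[(tert-butyldimethylsilyl)oxy]methyl}-10-methyl-3-methylidene-3a,4,5,8,9,10,11,11a-octahydrocyclodeca[b]furan-2(3H)-one
Product: 17 (3aR,4S,6E,10S,11aS)-4-hydroxy-6-(hydroxymethyl)-10-methyl-3-methylidene-3a,4,5,8,9,10,11,11a-octahydrocyclodeca[b]furan-2(3H)-one
Conditions: HF·pyridine, pyridine, THF, 0 °C → rt
Reagents that add atoms: none
Why: Fluoride-mediated desilylation removes both TBS groups, buffered HF·pyridine being compatible with the α-methylene lactone (the 3a descriptor changes only through CIP priority).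

**Step 14**
Reactants: 17 (3aR,4S,6E,10S,11aS)-4-hydroxy-6-(hydroxymethyl)-10-methyl-3-methylidene-3a,4,5,8,9,10,11,11a-octahydrocyclodeca[b]furan-2(3H)-one
Product: 18 [(3aR,4S,6E,10S,11aS)-4-hydroxy-10-methyl-3-methylidene-2-oxo-2,3,3a,4,5,8,9,10,11,11a-decahydrocyclodeca[b]furan-6-yl]methyl acetate
Conditions: Ac2O (1.05 equiv), 2,4,6-collidine, CH2Cl2, −40 → −20 °C
Reagents that add atoms: acetic anhydride, CC(=O)OC(C)=O
Why: Kinetically selective acetylation should take the primary allylic alcohol in preference to the hindered secondary alcohol next to the ring fusion.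

**Step 15**
Reactants: 18 [(3aR,4S,6E,10S,11aS)-4-hydroxy-10-methyl-3-methylidene-2-oxo-2,3,3a,4,5,8,9,10,11,11a-decahydrocyclodeca[b]furan-6-yl]methyl acetate; 19 [(tert-butyldimethylsilyl)oxy]acetic acid
Product: 20 (3aS,4S,6E,10S,11aS)-6-(acetoxymethyl)-10-methyl-3-methylidene-2-oxo-2,3,3a,4,5,8,9,10,11,11a-decahydrocyclodeca[b]furan-4-yl [(tert-butyldimethylsilyl)oxy]acetate
Conditions: DCC, DMAP (cat.), CH2Cl2, 0 °C → rt
Reagents that add atoms: none
Why: Steglich esterification acylates the remaining secondary alcohol with retention at C4, the silyl group on the glycolic acid preventing its self-condensation.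

**Step 16**
Reactants: 20 (3aS,4S,6E,10S,11aS)-6-(acetoxymethyl)-10-methyl-3-methylidene-2-oxo-2,3,3a,4,5,8,9,10,11,11a-decahydrocyclodeca[b]furan-4-yl [(tert-butyldimethylsilyl)oxy]acetate
Product: 21 (3aS,4S,6E,10S,11aS)-6-(acetoxymethyl)-10-methyl-3-methylidene-2-oxo-2,3,3a,4,5,8,9,10,11,11a-decahydrocyclodeca[b]furan-4-yl hydroxyacetate (CNP0156635.1)
Conditions: HF·pyridine, THF, 0 °C
Reagents that add atoms: none
Why: Desilylation of the primary silyl ether frees the glycolate hydroxyl, while the acetate, the glycolate ester and the α-methylene lactone are stable to buffered HF.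

**Compound list**

1 | (S)-citronellal, (3S)-3,7-dimethyloct-6-enal | O=CC[C@@H](C)CCC=C(C)C | starting material
2 | (3S)-1,1-dimethoxy-3,7-dimethyloct-6-ene | COC(OC)C[C@@H](C)CCC=C(C)C | intermediate
3 | secondary ozonide, 3-[(3S)-5,5-dimethoxy-3-methylpentyl]-5,5-dimethyl-1,2,4-trioxolane (epimers at the ring carbon) | COC(OC)C[C@@H](C)CCC1OOC(C)(C)O1 | intermediate
4 | (4S)-6,6-dimethoxy-4-methylhexanal | COC(OC)C[C@@H](C)CCC=O | intermediate
5 | (S)-4-methoxybenzyl glycidyl ether, (2S)-2-{[(4-methoxyphenyl)methoxy]methyl}oxirane | COc1ccc(COC[C@@H]2CO2)cc1 | starting material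
6 | triethyl phosphonoacetate | CCOC(=O)CP(=O)(OCC)OCC | starting material
7 | diethyl [(5S)-5-{[(4-methoxybenzyl)oxy]methyl}-2-oxooxolan-3-yl]phosphonate (C3 epimers) | CCOP(=O)(OCC)C1C[C@@H](COCc2ccc(OC)cc2)OC1=O | intermediate
8 | (3E,5S)-3-[(4S)-6,6-dimethoxy-4-methylhexylidene]-5-{[(4-methoxybenzyl)oxy]methyl}oxolan-2-one | COC(OC)C[C@@H](C)CC/C=C1\C[C@@H](COCc2ccc(OC)cc2)OC1=O | intermediate
9 | (2S,4E,8S)-4-(hydroxymethyl)-10,10-dimethoxy-1-[(4-methoxybenzyl)oxy]-8-methyldec-4-en-2-ol | COC(OC)C[C@@H](C)CC/C=C(/CO)C[C@H](O)COCc1ccc(OC)cc1 | intermediate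
10 | (2S,4E,8S)-2-[(tert-butyldimethylsilyl)oxy]-4-{[(tert-butyldimethylsilyl)oxy]methyl}-10,10-dimethoxy-1-[(4-methoxybenzyl)oxy]-8-methyldec-4-ene | COC(OC)C[C@@H](C)CC/C=C(/CO[Si](C)(C)C(C)(C)C)C[C@H](O[Si](C)(C)C(C)(C)C)COCc1ccc(OC)cc1 | intermediate
11 | (2S,4E,8S)-2-[(tert-butyldimethylsilyl)oxy]-4-{[(tert-butyldimethylsilyl)oxy]methyl}-10,10-dimethoxy-8-methyldec-4-en-1-ol | COC(OC)C[C@@H](C)CC/C=C(/CO[Si](C)(C)C(C)(C)C)C[C@H](O[Si](C)(C)C(C)(C)C)CO | intermediate
12 | (2S,4E,8S)-2-[(tert-butyldimethylsilyl)oxy]-4-{[(tert-butyldimethylsilyl)oxy]methyl}-10,10-dimethoxy-8-methyldec-4-enal | COC(OC)C[C@@H](C)CC/C=C(/CO[Si](C)(C)C(C)(C)C)C[C@H](O[Si](C)(C)C(C)(C)C)C=O | intermediate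
13 | (3S,6E,9S)-9-[(tert-butyldimethylsilyl)oxy]-7-{[(tert-butyldimethylsilyl)oxy]methyl}-1,1-dimethoxy-3-methylundec-6-en-10-yne | COC(OC)C[C@@H](C)CC/C=C(/CO[Si](C)(C)C(C)(C)C)C[C@H](O[Si](C)(C)C(C)(C)C)C#C | intermediate
14 | (3S,6E,9S)-9-[(tert-butyldimethylsilyl)oxy]-7-{[(tert-butyldimethylsilyl)oxy]methyl}-1,1-dimethoxy-3-methyldodeca-6,10,11-triene | COC(OC)C[C@@H](C)CC/C=C(/CO[Si](C)(C)C(C)(C)C)C[C@H](O[Si](C)(C)C(C)(C)C)C=C=C | intermediate
15 | (3S,6E,9S)-9-[(tert-butyldimethylsilyl)oxy]-7-{[(tert-butyldimethylsilyl)oxy]methyl}-3-methyldodeca-6,10,11-trienal | O=CC[C@@H](C)CC/C=C(/CO[Si](C)(C)C(C)(C)C)C[C@H](O[Si](C)(C)C(C)(C)C)C=C=C | intermediate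
16 | (3aS,4S,6E,10S,11aS)-4-[(tert-butyldimethylsilyl)oxy]-6-{[(tert-butyldimethylsilyl)oxy]methyl}-10-methyl-3-methylidene-3a,4,5,8,9,10,11,11a-octahydrocyclodeca[b]furan-2(3H)-one | C=C1C(=O)O[C@H]2C[C@@H](C)CC/C=C(/CO[Si](C)(C)C(C)(C)C)C[C@H](O[Si](C)(C)C(C)(C)C)[C@@H]12 | intermediate
17 | (3aR,4S,6E,10S,11aS)-4-hydroxy-6-(hydroxymethyl)-10-methyl-3-methylidene-3a,4,5,8,9,10,11,11a-octahydrocyclodeca[b]furan-2(3H)-one | C=C1C(=O)O[C@H]2C[C@@H](C)CC/C=C(/CO)C[C@H](O)[C@@H]12 | intermediate
18 | [(3aR,4S,6E,10S,11aS)-4-hydroxy-10-methyl-3-methylidene-2-oxo-2,3,3a,4,5,8,9,10,11,11a-decahydrocyclodeca[b]furan-6-yl]methyl acetate | C=C1C(=O)O[C@H]2C[C@@H](C)CC/C=C(/COC(C)=O)C[C@H](O)[C@@H]12 | intermediate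
19 | [(tert-butyldimethylsilyl)oxy]acetic acid | O=C(O)CO[Si](C)(C)C(C)(C)C | starting material
20 | (3aS,4S,6E,10S,11aS)-6-(acetoxymethyl)-10-methyl-3-methylidene-2-oxo-2,3,3a,4,5,8,9,10,11,11a-decahydrocyclodeca[b]furan-4-yl [(tert-butyldimethylsilyl)oxy]acetate | C=C1C(=O)O[C@H]2C[C@@H](C)CC/C=C(/COC(C)=O)C[C@H](OC(=O)CO[Si](C)(C)C(C)(C)C)[C@@H]12 | intermediate
21 | (3aS,4S,6E,10S,11aS)-6-(acetoxymethyl)-10-methyl-3-methylidene-2-oxo-2,3,3a,4,5,8,9,10,11,11a-decahydrocyclodeca[b]furan-4-yl hydroxyacetate | C=C1C(=O)O[C@H]2C[C@@H](C)CC/C=C(/COC(C)=O)C[C@H](OC(=O)CO)[C@@H]12 | target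

**Step count and risks**

Total step count: 16. Longest linear sequence: 15 steps (1 → 21 through steps 1, 2 and 4–16).

Step 12 (proposed new method). The ten-membered closure may lose to oligomerisation, the metal may engage the distal allene π-bond, or the aldehyde may add with the wrong facial sense and give the trans-fused lactone. The fallback uses known chemistry, sets out from 12 and comes back at 16. A Morita–Baylis–Hillman reaction of aldehyde 12 with methyl acrylate (DABCO) should give the hydroxy acrylate F1. SN2′ bromination (NBS, Me2S) should give the (Z)-2-(bromomethyl)enoate F2, and acetal hydrolysis (LiBF4, wet MeCN) the bromo aldehyde F3. Intramolecular Nozaki–Hiyama-type allylation (CrCl2, THF, high dilution) through the chair transition state of the ester-substituted allylchromium, followed by lactonisation on mild acid work-up, should then give the cis-fused lactone 16. In this variant C2–C3 comes from the acrylate and only C3a–C11a is made in the ring closure.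

Step 4. The olefination may give poor E/Z control at the trisubstituted alkene. The fallback sets out from 5 and comes back at 8. Opening of epoxide 5 with sodium diethyl malonate should give the α-ethoxycarbonyl lactone F4, and Krapcho dealkoxycarbonylation (NaCl, wet DMSO, 150 °C) the parent lactone F5. Aldol addition of its lithium enolate (LDA, −78 °C) to aldehyde 4 should give the β-hydroxy lactone F6. Mesylation (MsCl, Et3N) to the mesylate F7 and E1cB elimination with DBU should then give the thermodynamically preferred E-alkylidene lactone 8.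

Step 9. The α-silyloxy aldehyde may epimerise in basic methanol, which would erode the C4 centre. The fallback sets out from 12 and comes back at 13. Corey–Fuchs dibromo-olefination (CBr4, PPh3, 2,6-lutidine, CH2Cl2, 0 °C) should give the 1,1-dibromoalkene F8; n-BuLi (2.2 equiv, THF, −78 °C) and aqueous quench should then give alkyne 13 without any protic base meeting the aldehyde.

**Further compounds**

F1 | step 12 | methyl (4S,6E,10S)-4-[(tert-butyldimethylsilyl)oxy]-6-{[(tert-butyldimethylsilyl)oxy]methyl}-3-hydroxy-12,12-dimethoxy-10-methyl-2-methylidenedodec-6-enoate (C3 epimers) | COC(OC)C[C@@H](C)CC/C=C(/CO[Si](C)(C)C(C)(C)C)C[C@H](O[Si](C)(C)C(C)(C)C)C(O)C(=C)C(=O)OC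
F2 | step 12 | methyl (2Z,4S,6E,10S)-2-(bromomethyl)-4-[(tert-butyldimethylsilyl)oxy]-6-{[(tert-butyldimethylsilyl)oxy]methyl}-12,12-dimethoxy-10-methyldodeca-2,6-dienoate | COC(OC)C[C@@H](C)CC/C=C(/CO[Si](C)(C)C(C)(C)C)C[C@H](O[Si](C)(C)C(C)(C)C)/C=C(\CBr)C(=O)OC
F3 | step 12 | methyl (2Z,4S,6E,10S)-2-(bromomethyl)-4-[(tert-butyldimethylsilyl)oxy]-6-{[(tert-butyldimethylsilyl)oxy]methyl}-10-methyl-12-oxododeca-2,6-dienoate | O=CC[C@@H](C)CC/C=C(/CO[Si](C)(C)C(C)(C)C)C[C@H](O[Si](C)(C)C(C)(C)C)/C=C(\CBr)C(=O)OC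
F4 | step 4 | ethyl (5S)-5-{[(4-methoxybenzyl)oxy]methyl}-2-oxooxolane-3-carboxylate (C3 epimers) | CCOC(=O)C1C[C@@H](COCc2ccc(OC)cc2)OC1=O
F5 | step 4 | (5S)-5-{[(4-methoxybenzyl)oxy]methyl}oxolan-2-one | O=C1CC[C@@H](COCc2ccc(OC)cc2)O1
F6 | step 4 | (5S)-3-[(4S)-1-hydroxy-6,6-dimethoxy-4-methylhexyl]-5-{[(4-methoxybenzyl)oxy]methyl}oxolan-2-one (epimers at the two new centres) | COC(OC)C[C@@H](C)CCC(O)C1C[C@@H](COCc2ccc(OC)cc2)OC1=O
F7 | step 4 | methanesulfonate of F6 | COC(OC)C[C@@H](C)CCC(OS(C)(=O)=O)C1C[C@@H](COCc2ccc(OC)cc2)OC1=O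
F8 | step 9 | (3S,6E,9S)-11,11-dibromo-9-[(tert-butyldimethylsilyl)oxy]-7-{[(tert-butyldimethylsilyl)oxy]methyl}-1,1-dimethoxy-3-methylundeca-6,10-diene | COC(OC)C[C@@H](C)CC/C=C(/CO[Si](C)(C)C(C)(C)C)C[C@H](O[Si](C)(C)C(C)(C)C)C=C(Br)Br
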